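Left-handed substrate is the one to follow: the flask below asks how far it falls beneath the right-handed substrate.

| flask | left-handed substrate | right-handed substrate | reagent | precatalyst | remark | time |
|---|---|---|---|---|---|---|
| west | 1 M | 1 M | 2 M (fed, over 4.0 min) | 2.5 mM | run made earlier |  |
| south | 1 M | 1 M | 2 M (fed, over 4.0 min) | 10 mM | run made earlier |  |
| south-east | 0.50 M | 0.50 M | 2 M (fed, over 4.0 min) | 5 mM | run made earlier |  |
| flask | 1.0 M | 1.0 M | 2.00 M (fed, over 4.0 min) | 5.0 mM |  | 4.0 h |

| run | time / h | right-handed substrate / % | left-handed substrate / % |
|---|---|---|---|
| west | 0.200 | 50 | 47 |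
| west | 0.667 | 50 | 34 |
| west | 1.00 | 50 | 30 |
| west | 2.00 | 50 | 14 |
| west | 2.50 | 48 | 9 |
| west | 3.00 | 47 | 7 |
| south | 0.200 | 48 | 37 |
| south | 0.667 | 48 | 7 |
| south | 1.00 | 47 | 1 |
| south | 2.00 | 38 | 0 |
| south | 2.50 | 36 | 2 |
| south | 3.00 | 36 | 0 |
| south-east | 0.250 | 50 | 36 |
| south-east | 0.833 | 45 | 5 |
| south-east | 1.33 | 42 | 2 |
| south-east | 2.50 | 33 | 0 |
| south-east | 3.00 | 33 | 2 |

(each reading ± 1.5 percentage points)

- free catalyst is single-handed; left-handed substrate and right-handed substrate are mirror images of each other, charged as a racemate, each of them at the stated concentration
- what was read earlier has a scatter of 1.5 percentage points, one standard deviation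

* whether the excess of right-handed substrate over left-handed substrate among what is left of the two reaches 98 % by 4.0 h (yes / no)
* the highest excess of right-handed substrate over left-handed substrate among what is left of the two up to 4.0 h

Turn the target into a decay first. An excess of 98 % means left-handed substrate stands at 1.01 % of the right-handed, which is 4.60 natural-log units of decay while the right-handed holds roughly still. So the number to know well is the apparent rate constant of left-handed substrate: the slope of its logarithm between two readings, an average over that stretch and no true first-order constant.

Now test the charges. Precatalyst matters: west reads 0.680 h⁻¹ and south, with 4.00 times the precatalyst of west, reads 3.57 h⁻¹, which is 5.25 times as large. Substrate matters too: south-east, with half the flask's substrate at equal precatalyst, reads 3.39 h⁻¹. Borrow from west and south, then, whose substrate matches the flask's. Reagent charge and feed match too, so correct neither.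

The flask's precatalyst is the geometric mean of theirs, so take the geometric mean of the two averages as my estimate for the flask, 1.56 h⁻¹. Divide the decay needed by this average to get the clearing time, 2.95 h, which is shorter than the 4.0 h allowed. My answer is yes; that average carried to 4.0 h gives an excess of 99.6 %.

The forecast also says yes, with a top of 99 %: “it is likely yes, but marginally”.

The flask gives yes, with a top of >99.9 %.

    reagent + catalyst intermediate A → free catalyst + left-handed product (k = 2.28 M⁻¹ min⁻¹)
    free catalyst + left-handed substrate ⇌ catalyst intermediate A (K = 9.95 M⁻¹, k = 111 M⁻¹ min⁻¹)
    precatalyst → free catalyst (k = 0.248 min⁻¹)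
    reagent + catalyst intermediate B → free catalyst + right-handed product (k = 0.740 M⁻¹ min⁻¹)
    free catalyst + right-handed substrate ⇌ catalyst intermediate B (K = 0.700 M⁻¹, k = 833 M⁻¹ min⁻¹)
    free catalyst → spent catalyst (k = 0.00197 min⁻¹)

The flask reaches 98 % at 2.49 h, inside the clearing time, with 43.6 % right-handed substrate left. For west the clearing time is 6.76 h, beyond its last reading at 3.00 h, where the excess reads 74.1 %. One constant hides two steps. At 0.634 h in the flask, free catalyst enters catalyst intermediate A at 0.068 of its forward rate into catalyst intermediate B, yet reagent is used through catalyst intermediate A at 17 times its rate through catalyst intermediate B.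

(The numbers in the tables are simulated with constants of no real substance; the scatter is artificial.)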